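## Structural features

The target is an unsymmetrical ether of two 2-(2-phenylethyl)chromones. One half is a fully aromatic chromone with a free hydroxyl at C7′ and the ether oxygen at C6′. The other half is a 5,6,7,8-tetrahydrochromone in which a 4-pyranone (ring A) is fused through the C4a=C8a double bond to a saturated, tetra-oxygenated carbocycle (ring B). The halves are joined only by the C5–O–C6′ bond, so C5 is a secondary carbinol carbon that carries an aryloxy group and sits directly on the pyranone carbon C4a. Ring B holds four contiguous stereocentres, C5–C8 (5S,6S,7R,8S), with O5 and O8 on one face and O6 and O7 on the other (5,6-trans, 6,7-cis, 7,8-trans). The fragile points are C5 and C8: their oxygens are lost by β-elimination from any C8a ketone or C4a enolate, or by O1-assisted ionisation, after which ring B aromatises; the pyranone is also opened by strong base. The difficulty is twofold: to build ring B on the pyranone without passing through an enolisable β-alkoxy ketone, and to single out O5 among four similar oxygens for a hindered alkyl–aryl ether of fixed configuration. The key step exploits the fact that C4a=C8a is both the only C=C of ring B and an enol ether double bond (O1–C8a=C4a). The trans,cis,trans tetrad C5–C8 is that of C2–C5 of D-galactose, read with sugar C1 as C4a and sugar C6 as C8a (the reverse reading would need the L-sugar), so the two sugar termini can be joined by olefin/enol ether metathesis.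

## Logic of the disconnections

28 to 27. The bonds cut are the O–C bonds of the isopropylidene acetal on O6/O7 and of the methoxymethyl groups on O8 and O7′. All three are acetals, so one hydrolytic step removes them at the very end. The gain is that O6, O7, O8 and the phenol stay inert through every bond-forming step. The demand is an acid strong enough for the alkyl methoxymethyl ether that does not ionise the C5–O bond.

27 to 21 and 26. The bond cut is the aryl C6′–O bond, not C5–O. Cutting on the aryl side leaves the C5–O bond untouched, so the configuration of C5 is carried through unchanged, and the molecule falls into two halves of similar size. The demand is a C–O coupling of a hindered secondary alkoxide with an electron-rich aryl bromide under base mild enough for the pyranone. For that reason the phenol of 26 is masked, and masked as an acetal so that the last step frees it at no extra cost.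

26 to 25, then to 22 and 23. The bonds cut are O7′–CH2 of the methoxymethyl ether, then O1′–C2′ and C2′–C3′ of the aromatic pyranone. The gain is that 22 already holds the bromine and both oxygens in the right places. The demand is C-acylation of the polyanion of 22 at the methyl ketone rather than at oxygen.

21 to 20. The bond cut is O5–CH2Ar. O5 must be the one oxygen that can be freed without acid or base, hence an oxidatively cleaved benzyl-type ether. The demand is that the oxidant leaves the pyranone and the acetals alone.

20 to 14 and 17, and 17 to 15 and 16. The bonds cut are C4–C4a and O1–C8a, which removes ring A. Both bonds end on the enol ether carbons of 14, whose polarity (C4a nucleophilic, C8a acetal-forming) matches an acylketene, so ring A and its side chain come from one reagent. 17 is cut at the CH2–CH2Ph bond. The demand is a neutral thermal cycloaddition and loss of methanol from C8a rather than of the C5 oxygen.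

14 to 13 (the key disconnection). The bond cut is C4a=C8a. It is the only C=C of ring B, and cutting it unfolds the ring to an acyclic chain whose four stereocentres are all carbinol centres, that is, a hexose. The gain is one ring and no stereocentre to make. The demand is a catalyst that loads on the vinyl end, tolerates the enol ether, and works without acid.

13 to 12, 11 and 10. The bond cut is C8a=CH2, then the oxidation level of C8a is taken back from ester to primary alcohol. The gain is that the enol ether is made last and from a stable ester. The demand is a non-basic methylenation (no epimerisation at C8, no β-elimination of O7) and an oxidation that spares the alkene and the p-methoxybenzyl ether.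

10 to 9, 8 and 7. The bonds cut are the O–Si bond on the C8a oxygen, O8–CH2OMe, and C4a=CH2; the last one re-closes the chain to a pyranose. In 7 the future O8 is the ring oxygen and the future C4a is the anomeric carbon, so O8 is told apart from O5 without any selective reaction. The demand is an ylide that neither epimerises C5 nor eliminates O6.

7 to 5, 4, 3, 2 and 1. The bonds cut are the anomeric O–allyl bond, O5–CH2Ar, the O–Si bond, the O6/O7 acetal and the glycosidic bond. On the pyranoside the only cis-diol takes the acetonide, the only primary hydroxyl takes the silyl group, and the single hydroxyl left is the future O5. The gain is that every oxygen of ring B is differentiated by the sugar template. The demand is a neutral anomeric deprotection.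

## Other disconnections considered

Alternative 1: The cut is C4a–C5, made while the C5–O–aryl bond is already present. Ring B is unfolded to the aryl 6-deoxyhex-5-enopyranoside A1 of the D-manno series; its anomeric carbon is the future C5 and its aglycone is the benzyl-protected aromatic chromone. In the forward step TiCl3(OiPr) would bind the ring oxygen of A1 and break the endocyclic C1–O5 bond to an aryloxy-stabilised oxocarbenium ion and a titanium enolate. The enolate carbon (future C4a) would then close onto the cationic carbon in a 6-(enolendo)-exo-trig aldol-type step, giving ketone A2 with the aglycone retained.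
- In its favour: the hindered C5–O–aryl ether is made as a glycosidic bond (the 1,2-trans α-mannoside is the easy anomer), so no late cross-coupling is needed. On this point it is better than the chosen plan.
- Equal: C6–C8 also come from a hexose, and the route to A2 should be shorter than the route to 14.
- Against: an aryloxide is a good leaving group and a poor donor, so exocyclic cleavage with loss of the aglycone should compete, and the chromone carbonyl offers the Lewis acid a second binding site.
- Against: A2 is a β-aryloxy ketone. Ring A can only be added by enolising it toward C4a, which is exactly the enolate that expels the aryloxide and starts aromatisation; enolisation toward C8 competes as well.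
- Against: the benzyl ethers would have to be removed by hydrogenolysis in the presence of two pyranone double bonds and a doubly activated C5–O bond.
- Comparison: both plans read ring B as a hexose. The alternative places the fragile C5 centre on the anomeric carbon, where its configuration rests on retention in an ion-pair process; the chosen plan carries it as an ordinary ether stereocentre. The alternative needs a strong Lewis acid and later an enolate; the chosen plan needs a neutral metal alkylidene and a neutral cycloaddition. In step count the alternative is probably ahead up to ring B and behind after it, so the two are about level, with the alternative's risk concentrated after its key step.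

Alternative 2: The cut is C5–O and C8–O together. Ring B comes from the enantiopure enone A3, converted into its cross-conjugated silyl dienol ether A4, a 2-silyloxy-1,3-cyclohexadiene. In the forward step singlet oxygen (O2, tetraphenylporphyrin, visible light, low temperature) would add across C5 and C8 of A4 on the face opposite the dioxolane. The product would be endoperoxide A5, with the C8a silyl enol ether left in place for ring A.
- In its favour: two C–O bonds and two stereocentres are made in one step, and the acetonide should direct them to exactly the target's trans,cis,trans pattern. In bonds formed per step and in length it is better than the chosen plan.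
- Against: making A4 means enolising A3 toward C8, which puts the C7 oxygen β to the enolate and invites elimination and aromatisation.
- Against: silyl enol ethers can react with singlet oxygen by ene and silyl-migration pathways as well.
- Against: A5 carries a peroxide next to an enol silane and would not survive a thermal annulation, so the O–O bond has to be reduced first. The two new hydroxyls at C5 and C8 are then nearly equivalent, and one of them must be arylated while the other stays free.
- Comparison: the chosen plan has O5 and O8 differentiated from the start, because one is the sugar's ring oxygen and the other an ordinary hydroxyl; on this point the chosen plan is clearly better. The alternative sets stereochemistry by substrate-controlled cycloaddition, the chosen plan sets none. Step economy favours the alternative, robustness and the end game favour the chosen plan.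

Alternative 3: The cut is C4–C4a and O1–C8a, so ring A is removed from a carbasugar enol silane A7. In the forward step thermolysis of the dioxinone would release (3-phenylpropanoyl)ketene, which adds across C8a=C4a of A7; loss of trimethylsilanol gives the protected tetrahydrochromone A8.
- Equal: this is the same ring A construction that the chosen plan uses directly after its key step.
- Slightly better: a silanol should leave more readily than methanol in the aromatising step, and O5 is freed by fluoride instead of an oxidant.
- Against: the disconnection does not say how A7 is reached. The obvious precursor, ring B ketone A6, must be enolised toward C4a, which places the C5 oxygen β to the enolate (elimination), and C4a must be chosen over C8. A trimethylsilyl enol ether is also awkward to purify and store.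
- Comparison: the two plans complement each other. The chosen plan can be read as this alternative with a defined, enolate-free entry to the ring B enol ether. After the enol ether the step count is the same, and the alternative would be ahead only if A6 were both quickly available and stable to enolisation.

Key step: step 12

Assumption: the anomer mixture of 7, the E/Z mixture of 6 and the C4a/C8a mixture of 19 are carried on as such, because these centres become sp2 or are lost in the same or a later step.

## Steps

Step 1
Reactants: 1 D-galactose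
Product: 2 allyl α-D-galactopyranoside
Conditions: allyl alcohol (solvent), Amberlite IR-120 (H+ form), 80 °C; crystallisation from EtOH
Reagents that add atoms: allyl alcohol, C=CCO
Why: Fischer glycosidation under equilibrating conditions; the α-pyranoside is favoured by the anomeric effect and should be the isomer that crystallises, and the anomeric configuration is erased in step 6 in any case.

Step 2
Reactants: 2 allyl α-D-galactopyranoside
Product: 3 allyl 3,4-O-isopropylidene-α-D-galactopyranoside
Conditions: Me2C(OMe)2, CSA (cat.), acetone, rt; Et3N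
Reagents that add atoms: 2,2-dimethoxypropane, COC(C)(C)OC
Why: Acid-catalysed transacetalisation under thermodynamic control should place the dioxolane on the only cis-vicinal diol (O3/O4, the future O6/O7), leaving O2–H and O6–H free.

Step 3
Reactants: 3 allyl 3,4-O-isopropylidene-α-D-galactopyranoside
Product: 4 allyl 6-O-(tert-butyldiphenylsilyl)-3,4-O-isopropylidene-α-D-galactopyranoside
Conditions: TBDPSCl, imidazole, DMF, 0 °C
Reagents that add atoms: tert-butyl(chloro)diphenylsilane, CC(C)(C)[Si](Cl)(c1ccccc1)c1ccccc1
Why: Silylation with a bulky chlorosilane is selective for the primary hydroxyl; the diphenyl-tert-butylsilyl group is chosen because it does not migrate under the basic conditions of steps 4 and 6.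

Step 4
Reactants: 4 allyl 6-O-(tert-butyldiphenylsilyl)-3,4-O-isopropylidene-α-D-galactopyranoside
Product: 5 allyl 6-O-(tert-butyldiphenylsilyl)-3,4-O-isopropylidene-2-O-(4-methoxybenzyl)-α-D-galactopyranoside
Conditions: NaH, PMBCl, Bu4NI (cat.), DMF, 0 °C to rt
Reagents that add atoms: 4-methoxybenzyl chloride, COc1ccc(CCl)cc1
Why: Williamson etherification of the one remaining hydroxyl (sugar O2, the future O5) installs the only group of the route that is later removed oxidatively.

Step 5
Reactants: 5 allyl 6-O-(tert-butyldiphenylsilyl)-3,4-O-isopropylidene-2-O-(4-methoxybenzyl)-α-D-galactopyranoside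
Product: 7 6-O-(tert-butyldiphenylsilyl)-3,4-O-isopropylidene-2-O-(4-methoxybenzyl)-D-galactopyranose (lactol as an anomer mixture), via prop-1-enyl glycoside 6 (not isolated)
Conditions: [Ir(cod)(PMePh2)2]PF6 (cat., activated with H2), THF, rt; then I2, NaHCO3, THF–H2O, rt
Reagents that add atoms: none
Why: Iridium-hydride-catalysed isomerisation of the allyl to the prop-1-enyl glycoside, then iodonium-induced hydrolysis of that enol ether, frees the anomeric hydroxyl at neutral pH, so the acetonide, silyl ether and p-methoxybenzyl ether are untouched.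

Step 6
Reactants: 7 6-O-(tert-butyldiphenylsilyl)-3,4-O-isopropylidene-2-O-(4-methoxybenzyl)-D-galactopyranose
Product: 8 7-O-(tert-butyldiphenylsilyl)-1,2-dideoxy-4,5-O-isopropylidene-3-O-(4-methoxybenzyl)-D-galacto-hept-1-enitol (6-OH free)
Conditions: Ph3PCH3Br, KOtBu, THF, 0 to 45 °C (ylide in excess)
Reagents that add atoms: methyltriphenylphosphonium bromide, C[P+](c1ccccc1)(c1ccccc1)c1ccccc1.[Br-]
Why: Wittig methylenation of the hydroxy aldehyde in equilibrium with the lactol turns sugar C1 into the vinyl CH (future C4a) and releases the ring oxygen as the free hydroxyl that becomes O8; the non-stabilised ylide reacts faster than the α-alkoxy aldehyde epimerises, and C2–C5 of the sugar are not touched.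

Step 7
Reactants: 8 7-O-(tert-butyldiphenylsilyl)-1,2-dideoxy-4,5-O-isopropylidene-3-O-(4-methoxybenzyl)-D-galacto-hept-1-enitol
Product: 9 7-O-(tert-butyldiphenylsilyl)-1,2-dideoxy-4,5-O-isopropylidene-3-O-(4-methoxybenzyl)-6-O-(methoxymethyl)-D-galacto-hept-1-enitol
Conditions: MOMCl, iPr2NEt, Bu4NI (cat.), CH2Cl2, 0 to 40 °C
Reagents that add atoms: chloromethyl methyl ether, COCCl
Why: Alkylation of the single free hydroxyl with the small methoxymethyl group, which is stable to fluoride, the titanium and ruthenium reagents and 110 °C, and adds little bulk next to the future enol ether.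

Step 8
Reactants: 9 7-O-(tert-butyldiphenylsilyl)-1,2-dideoxy-4,5-O-isopropylidene-3-O-(4-methoxybenzyl)-6-O-(methoxymethyl)-D-galacto-hept-1-enitol
Product: 10 1,2-dideoxy-4,5-O-isopropylidene-3-O-(4-methoxybenzyl)-6-O-(methoxymethyl)-D-galacto-hept-1-enitol (7-OH free)
Conditions: Bu4NF, THF, 0 °C to rt
Reagents that add atoms: none
Why: Fluoride cleaves the only silyl ether; no neighbouring hydroxyl is free, so no group can migrate.

Step 9
Reactants: 10 1,2-dideoxy-4,5-O-isopropylidene-3-O-(4-methoxybenzyl)-6-O-(methoxymethyl)-D-galacto-hept-1-enitol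
Product: 11 (2S,3R,4R,5S)-3,4-(isopropylidenedioxy)-5-[(4-methoxybenzyl)oxy]-2-(methoxymethoxy)hept-6-enoic acid
Conditions: TEMPO (cat.), PhI(OAc)2, MeCN–H2O (1:1), rt
Reagents that add atoms: water, O
Why: Oxoammonium oxidation of the primary alcohol through the aldehyde hydrate to the acid; the conditions are near neutral, so the α-alkoxy centre (future C8) should not epimerise, and the alkene and the benzyl-type ether are inert.

Step 10
Reactants: 11 (2S,3R,4R,5S)-3,4-(isopropylidenedioxy)-5-[(4-methoxybenzyl)oxy]-2-(methoxymethoxy)hept-6-enoic acid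
Product: 12 methyl (2S,3R,4R,5S)-3,4-(isopropylidenedioxy)-5-[(4-methoxybenzyl)oxy]-2-(methoxymethoxy)hept-6-enoate
Conditions: MeI, KHCO3, DMF, rt
Reagents that add atoms: iodomethane, CI
Why: O-Alkylation of the carboxylate with a base too weak to deprotonate the α-carbon, so neither epimerisation nor β-elimination of the acetonide oxygen is expected.

Step 11
Reactants: 12 methyl (2S,3R,4R,5S)-3,4-(isopropylidenedioxy)-5-[(4-methoxybenzyl)oxy]-2-(methoxymethoxy)hept-6-enoate
Product: 13 (3S,4R,5R,6S)-2-methoxy-4,5-(isopropylidenedioxy)-6-[(4-methoxybenzyl)oxy]-3-(methoxymethoxy)octa-1,7-diene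
Conditions: Cp2TiMe2 (2.5 equiv), toluene–THF, 65 °C, dark; filtration through basic alumina
Reagents that add atoms: Cp2TiMe2, C[Ti](C)(C1C=CC=C1)C1C=CC=C1
Why: Petasis methylenation: thermally formed Cp2Ti=CH2 converts the ester C=O into the 1-methoxyvinyl group through an oxatitanacyclobutane; the reagent is non-basic, so the α-stereocentre is safe, and its reversible addition to the terminal alkene causes no net change at this temperature.

Step 12
Reactants: 13 (3S,4R,5R,6S)-2-methoxy-4,5-(isopropylidenedioxy)-6-[(4-methoxybenzyl)oxy]-3-(methoxymethoxy)octa-1,7-diene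
Product: 14 (3S,4R,5R,6S)-1-methoxy-4,5-(isopropylidenedioxy)-3-[(4-methoxybenzyl)oxy]-6-(methoxymethoxy)cyclohex-1-ene (ring B; C1 = C8a, C2 = C4a, C3–C6 = C5–C8 of the target)
Conditions: second-generation Grubbs catalyst (H2IMes)(PCy3)Cl2Ru=CHPh (5–10 mol%), 1,4-benzoquinone (10 mol%), degassed toluene (0.005 M), 70 °C, N2 sparge; chromatography on Et3N-deactivated silica
Reagents that add atoms: none
Why: The 14-electron ruthenium alkylidene released from (H2IMes)(PCy3)Cl2Ru=CHPh first undergoes [2+2] cycloaddition and cycloreversion with the monosubstituted vinyl group (future C4a), and the new alkylidene then adds across the tethered 1-methoxyvinyl group with ruthenium on the CH2 terminus, so that cycloreversion forms C4a=C8a and releases Ru=CH2, which continues the cycle with loss of ethene. The closest known reaction type is ring-closing metathesis of olefin-tethered alkyl and silyl enol ethers to carbocyclic enol ethers. The one ring closed is the six-membered carbocycle, formed as a cyclohexene with the new double bond endocyclic through a ruthenacyclobutane; the two reacting arms are held cis on the dioxolane, so the chain is already folded. No stereocentre is formed: C5–C8 are C2–C5 of the sugar and none of them is α to a carbonyl group at any stage. The selectivity needed is loading of the catalyst on the vinyl group and not on the enol ether, where a heteroatom-stabilised ruthenium carbene that turns over poorly would result; the 1,1-disubstitution and the flanking methoxymethoxy group of the enol ether slow that pathway, whereas the allylic ether terminus is an ordinary fast-initiating olefin. High dilution should suppress dimerisation at the vinyl end, benzoquinone should intercept ruthenium hydrides that would isomerise the allylic ether, and base-treated silica keeps the acid-labile product, an enol ether with an allylic leaving group, intact.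

Step 13
Reactants: 15 2,2,6-trimethyl-4H-1,3-dioxin-4-one; 16 benzyl bromide
Product: 17 2,2-dimethyl-6-(2-phenylethyl)-4H-1,3-dioxin-4-one
Conditions: LiN(iPr)2, THF–DMPU, −78 °C; then 16, −78 to −30 °C
Reagents that add atoms: none
Why: The lithium dienolate of the dioxinone is alkylated by the reactive benzylic halide at the γ-carbon (the 6-methyl group) in the presence of a polar cosolvent, which extends the side chain to the phenethyl group.

Step 14
Reactants: 14 (3S,4R,5R,6S)-1-methoxy-4,5-(isopropylidenedioxy)-3-[(4-methoxybenzyl)oxy]-6-(methoxymethoxy)cyclohex-1-ene; 17 2,2-dimethyl-6-(2-phenylethyl)-4H-1,3-dioxin-4-one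
Product: 20 (5S,6R,7R,8S)-6,7-(isopropylidenedioxy)-5-[(4-methoxybenzyl)oxy]-8-(methoxymethoxy)-2-(2-phenylethyl)-5,6,7,8-tetrahydro-4H-chromen-4-one, via acylketene 18 (not isolated), via 8a-methoxy cycloadduct 19 (not isolated)
Conditions: 17 (3 equiv, slow addition), toluene, 110 °C, N2 sweep; then PPTS (cat.), 50 °C
Reagents that add atoms: none
Why: Retro-[4+2] loss of acetone from 17 gives (3-phenylpropanoyl)ketene, which reacts as a 1-oxadiene with the enol ether in a polarity-matched [4+2] addition (C4a to the ketene carbon, the acyl oxygen to C8a). Mild acid then ionises the C8a–OMe acetal and the C4a proton is lost, so methanol and not the C5 oxygen leaves and the aromatic 4-pyranone results; no enolate is formed and C5–C8 are untouched.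

Step 15
Reactants: 20 (5S,6R,7R,8S)-6,7-(isopropylidenedioxy)-5-[(4-methoxybenzyl)oxy]-8-(methoxymethoxy)-2-(2-phenylethyl)-5,6,7,8-tetrahydro-4H-chromen-4-one
Product: 21 (5S,6R,7R,8S)-5-hydroxy-6,7-(isopropylidenedioxy)-8-(methoxymethoxy)-2-(2-phenylethyl)-5,6,7,8-tetrahydro-4H-chromen-4-one
Conditions: DDQ, CH2Cl2–pH 7 phosphate buffer (10:1), 0 °C to rt
Reagents that add atoms: none
Why: Oxidative cleavage of the electron-rich benzyl ether by hydride abstraction and hydrolysis of the oxocarbenium ion; the electron-poor pyranone and the acetals are not oxidised, and the C5–O bond is retained.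

Step 16
Reactants: 22 1-(5-bromo-2,4-dihydroxyphenyl)ethanone; 23 3-phenylpropanoyl chloride
Product: 25 6-bromo-7-hydroxy-2-(2-phenylethyl)-4H-chromen-4-one, via 1,3-diketone 24 (not isolated)
Conditions: LiN(SiMe3)2 (4 equiv), THF, −78 to −10 °C; 23, −78 °C to rt; aq. HCl; then H2SO4 (cat.), AcOH, 95 °C
Reagents that add atoms: none
Why: Claisen-type C-acylation of the lithium polyanion of the dihydroxyacetophenone at the enolate carbon gives the 1,3-diketone without protection of the phenols, and acid-catalysed cyclodehydration through the ortho-hydroxyl closes the chromone.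

Step 17
Reactants: 25 6-bromo-7-hydroxy-2-(2-phenylethyl)-4H-chromen-4-one
Product: 26 6-bromo-7-(methoxymethoxy)-2-(2-phenylethyl)-4H-chromen-4-one
Conditions: MOMCl, iPr2NEt, CH2Cl2, 0 °C to rt
Reagents that add atoms: chloromethyl methyl ether, COCCl
Why: O-Alkylation of the single phenol; a phenoxide next to the bromide would deactivate the aryl halide and could quench the photocatalyst in step 18, and an aryl methoxymethyl ether falls off in the final acid step.

Step 18
Reactants: 21 (5S,6R,7R,8S)-5-hydroxy-6,7-(isopropylidenedioxy)-8-(methoxymethoxy)-2-(2-phenylethyl)-5,6,7,8-tetrahydro-4H-chromen-4-one; 26 6-bromo-7-(methoxymethoxy)-2-(2-phenylethyl)-4H-chromen-4-one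
Product: 27 (5S,6R,7R,8S)-6,7-(isopropylidenedioxy)-8-(methoxymethoxy)-5-{[7-(methoxymethoxy)-4-oxo-2-(2-phenylethyl)-4H-chromen-6-yl]oxy}-2-(2-phenylethyl)-5,6,7,8-tetrahydro-4H-chromen-4-one
Conditions: 26 (2 equiv), NiBr2(dme) (10 mol%), 4,4′-di-tert-butyl-2,2′-bipyridine (10 mol%), [Ir{dF(CF3)ppy}2(dtbbpy)]PF6 (1 mol%), quinuclidine (10 mol%), K2CO3, MeCN, blue LEDs (450 nm), rt
Reagents that add atoms: none
Why: Nickel/photoredox C–O cross-coupling of an aryl bromide with a secondary alcohol: oxidative addition of 26 to low-valent nickel, exchange of bromide for the alkoxide of 21, and photocatalytic oxidation to trivalent nickel, which reductively eliminates the aryl–oxygen bond. The C5–O bond is never broken, so C5 keeps its configuration, and the carbonate/quinuclidine base is too weak to open the pyranones.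

Step 19
Reactants: 27 (5S,6R,7R,8S)-6,7-(isopropylidenedioxy)-8-(methoxymethoxy)-5-{[7-(methoxymethoxy)-4-oxo-2-(2-phenylethyl)-4H-chromen-6-yl]oxy}-2-(2-phenylethyl)-5,6,7,8-tetrahydro-4H-chromen-4-one
Product: 28 (5S,6S,7R,8S)-6,7,8-trihydroxy-5-{[7-hydroxy-4-oxo-2-(2-phenylethyl)-4H-chromen-6-yl]oxy}-2-(2-phenylethyl)-5,6,7,8-tetrahydro-4H-chromen-4-one (CNP0248258.1)
Conditions: HCl (3 M aq.)–THF (1:1), 45 °C
Reagents that add atoms: none
Why: Acid hydrolysis of three acetal-type groups in one operation (aryl methoxymethyl ether and dioxolane first, the alkyl methoxymethyl ether at O8 last); only O–C bonds of the protecting groups are broken, and protonation of the pyranone carbonyl in this medium should disfavour ionisation at C5, so all four stereocentres are retained.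

## Compound list

1 | D-galactose | OC[C@H]1OC(O)[C@H](O)[C@@H](O)[C@H]1O | starting material
2 | allyl α-D-galactopyranoside | OC[C@H]1O[C@H](OCC=C)[C@H](O)[C@@H](O)[C@H]1O | intermediate
3 | allyl 3,4-O-isopropylidene-α-D-galactopyranoside | OC[C@H]1O[C@H](OCC=C)[C@H](O)[C@H]2OC(C)(C)O[C@H]21 | intermediate
4 | allyl 6-O-(tert-butyldiphenylsilyl)-3,4-O-isopropylidene-α-D-galactopyranoside | CC(C)(C)[Si](c1ccccc1)(c1ccccc1)OC[C@H]1O[C@H](OCC=C)[C@H](O)[C@H]2OC(C)(C)O[C@H]21 | intermediate
5 | allyl 6-O-(tert-butyldiphenylsilyl)-3,4-O-isopropylidene-2-O-(4-methoxybenzyl)-α-D-galactopyranoside | CC(C)(C)[Si](c1ccccc1)(c1ccccc1)OC[C@H]1O[C@H](OCC=C)[C@H](OCc3ccc(OC)cc3)[C@H]2OC(C)(C)O[C@H]21 | intermediate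
6 | prop-1-enyl 6-O-(tert-butyldiphenylsilyl)-3,4-O-isopropylidene-2-O-(4-methoxybenzyl)-α-D-galactopyranoside (E/Z mixture) | CC(C)(C)[Si](c1ccccc1)(c1ccccc1)OC[C@H]1O[C@H](OC=CC)[C@H](OCc3ccc(OC)cc3)[C@H]2OC(C)(C)O[C@H]21 | intermediate (not isolated)
7 | 6-O-(tert-butyldiphenylsilyl)-3,4-O-isopropylidene-2-O-(4-methoxybenzyl)-D-galactopyranose (anomer mixture) | CC(C)(C)[Si](c1ccccc1)(c1ccccc1)OC[C@H]1OC(O)[C@H](OCc3ccc(OC)cc3)[C@H]2OC(C)(C)O[C@H]21 | intermediate
8 | 7-O-(tert-butyldiphenylsilyl)-1,2-dideoxy-4,5-O-isopropylidene-3-O-(4-methoxybenzyl)-D-galacto-hept-1-enitol | C=C[C@H](OCc1ccc(OC)cc1)[C@H]1OC(C)(C)O[C@H]1[C@H](O)CO[Si](c1ccccc1)(c1ccccc1)C(C)(C)C | intermediate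
9 | 7-O-(tert-butyldiphenylsilyl)-1,2-dideoxy-4,5-O-isopropylidene-3-O-(4-methoxybenzyl)-6-O-(methoxymethyl)-D-galacto-hept-1-enitol | C=C[C@H](OCc1ccc(OC)cc1)[C@H]1OC(C)(C)O[C@H]1[C@H](OCOC)CO[Si](c1ccccc1)(c1ccccc1)C(C)(C)C | intermediate
10 | 1,2-dideoxy-4,5-O-isopropylidene-3-O-(4-methoxybenzyl)-6-O-(methoxymethyl)-D-galacto-hept-1-enitol | C=C[C@H](OCc1ccc(OC)cc1)[C@H]1OC(C)(C)O[C@H]1[C@H](OCOC)CO | intermediate
11 | (2S,3R,4R,5S)-3,4-(isopropylidenedioxy)-5-[(4-methoxybenzyl)oxy]-2-(methoxymethoxy)hept-6-enoic acid | C=C[C@H](OCc1ccc(OC)cc1)[C@H]1OC(C)(C)O[C@H]1[C@H](OCOC)C(=O)O | intermediate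
12 | methyl (2S,3R,4R,5S)-3,4-(isopropylidenedioxy)-5-[(4-methoxybenzyl)oxy]-2-(methoxymethoxy)hept-6-enoate | C=C[C@H](OCc1ccc(OC)cc1)[C@H]1OC(C)(C)O[C@H]1[C@H](OCOC)C(=O)OC | intermediate
13 | (3S,4R,5R,6S)-2-methoxy-4,5-(isopropylidenedioxy)-6-[(4-methoxybenzyl)oxy]-3-(methoxymethoxy)octa-1,7-diene | C=C[C@H](OCc1ccc(OC)cc1)[C@H]1OC(C)(C)O[C@H]1[C@H](OCOC)C(OC)=C | intermediate
14 | (3S,4R,5R,6S)-1-methoxy-4,5-(isopropylidenedioxy)-3-[(4-methoxybenzyl)oxy]-6-(methoxymethoxy)cyclohex-1-ene | COC1=C[C@H](OCc2ccc(OC)cc2)[C@H]2OC(C)(C)O[C@H]2[C@@H]1OCOC | intermediate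
15 | 2,2,6-trimethyl-4H-1,3-dioxin-4-one | CC1=CC(=O)OC(C)(C)O1 | starting material
16 | benzyl bromide | BrCc1ccccc1 | starting material
17 | 2,2-dimethyl-6-(2-phenylethyl)-4H-1,3-dioxin-4-one | CC1(C)OC(=O)C=C(CCc2ccccc2)O1 | intermediate
18 | (3-phenylpropanoyl)ketene (5-phenylpent-1-ene-1,3-dione) | O=C=CC(=O)CCc1ccccc1 | intermediate (not isolated)
19 | 8a-methoxy-4a,5,6,7,8,8a-hexahydro-4H-chromen-4-one cycloadduct (C5–C8 as in 14; C4a/C8a mixture) | COC12OC(CCc3ccccc3)=CC(=O)C1[C@H](OCc1ccc(OC)cc1)[C@H]1OC(C)(C)O[C@H]1[C@@H]2OCOC | intermediate (not isolated)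
20 | (5S,6R,7R,8S)-6,7-(isopropylidenedioxy)-5-[(4-methoxybenzyl)oxy]-8-(methoxymethoxy)-2-(2-phenylethyl)-5,6,7,8-tetrahydro-4H-chromen-4-one | O=c1cc(CCc2ccccc2)oc2c1[C@H](OCc1ccc(OC)cc1)[C@H]1OC(C)(C)O[C@H]1[C@@H]2OCOC | intermediate
21 | (5S,6R,7R,8S)-5-hydroxy-6,7-(isopropylidenedioxy)-8-(methoxymethoxy)-2-(2-phenylethyl)-5,6,7,8-tetrahydro-4H-chromen-4-one | O=c1cc(CCc2ccccc2)oc2c1[C@H](O)[C@H]1OC(C)(C)O[C@H]1[C@@H]2OCOC | intermediate
22 | 1-(5-bromo-2,4-dihydroxyphenyl)ethanone | CC(=O)c1cc(Br)c(O)cc1O | starting material
23 | 3-phenylpropanoyl chloride | O=C(Cl)CCc1ccccc1 | starting material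
24 | 1-(5-bromo-2,4-dihydroxyphenyl)-5-phenylpentane-1,3-dione | O=C(CC(=O)CCc1ccccc1)c1cc(Br)c(O)cc1O | intermediate (not isolated)
25 | 6-bromo-7-hydroxy-2-(2-phenylethyl)-4H-chromen-4-one | O=c1cc(CCc2ccccc2)oc2cc(O)c(Br)cc12 | intermediate
26 | 6-bromo-7-(methoxymethoxy)-2-(2-phenylethyl)-4H-chromen-4-one | O=c1cc(CCc2ccccc2)oc2cc(OCOC)c(Br)cc12 | intermediate
27 | (5S,6R,7R,8S)-6,7-(isopropylidenedioxy)-8-(methoxymethoxy)-5-{[7-(methoxymethoxy)-4-oxo-2-(2-phenylethyl)-4H-chromen-6-yl]oxy}-2-(2-phenylethyl)-5,6,7,8-tetrahydro-4H-chromen-4-one | O=c1cc(CCc2ccccc2)oc2c1[C@H](Oc1cc3c(=O)cc(CCc4ccccc4)oc3cc1OCOC)[C@H]1OC(C)(C)O[C@H]1[C@@H]2OCOC | intermediate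
28 | (5S,6S,7R,8S)-6,7,8-trihydroxy-5-{[7-hydroxy-4-oxo-2-(2-phenylethyl)-4H-chromen-6-yl]oxy}-2-(2-phenylethyl)-5,6,7,8-tetrahydro-4H-chromen-4-one (CNP0248258.1) | O=c1cc(CCc2ccccc2)oc2c1[C@H](Oc1cc3c(=O)cc(CCc4ccccc4)oc3cc1O)[C@@H](O)[C@@H](O)[C@@H]2O | target

## Step count and least certain steps

Total: 19 steps. Longest linear sequence: 16 steps from 1 (steps 1–12, 14, 15, 18, 19); steps 13, 16 and 17 prepare the two side fragments.

Step 12 (key step). The most likely failure is slow ring closure at the electron-rich, 1,1-disubstituted enol ether. Catalyst decomposition, double-bond migration at the allylic ether terminus and dimerisation at the vinyl end could then take over, and adventitious acid could hydrolyse the enol ether. The fallback sets out from 13 and returns at 20. The enol ether of 13 is hydrolysed (oxalic acid, wet THF, 0 °C) to the methyl ketone F1. Its kinetic enolate is trapped (KN(SiMe3)2, TBSCl, THF, −78 °C) as the 2-silyloxy-1,7-diene F2; deprotonation at the methyl group cannot trigger β-elimination. F2 is closed with (H2IMes)(PCy3)Cl2Ru=CHPh to the cyclic silyl enol ether F3, the enol ether class for which carbocyclic ring-closing metathesis is best established. F3 is then heated with 17 as in step 14, where loss of tert-butyldimethylsilanol instead of methanol gives 20.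

Step 18. The most likely failure is unproductive consumption of the aryl bromide by hydrodehalogenation while 21 is recovered. The hindered secondary alkoxide exchanges slowly onto an electron-rich, ortho-substituted aryl–nickel species, and C–O reductive elimination is slowest for electron-rich aryl groups. The fallback sets out from 21 and 26 and returns at 27; it makes the C5–O bond instead of the aryl–O bond, by two inversions.
- Mitsunobu reaction of 21 with 4-nitrobenzoic acid (PPh3, DIAD, toluene) gives the inverted 5-epi 4-nitrobenzoate F4.
- Methanolysis (K2CO3, MeOH, 0 °C) gives the 5-epi alcohol F5.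
- 26 is borylated (B2pin2, PdCl2(dppf), KOAc, dioxane, 90 °C) to the pinacol boronate F6 and oxidised (NaBO3, THF–H2O, rt) to the 6-hydroxychromone F7.
- Mitsunobu etherification of F5 with the phenol F7 (PPh3, DIAD, toluene) inverts C5 a second time and gives 27.

Step 14. The most likely failure is that the hindered, inductively deactivated trisubstituted enol ether traps the acylketene more slowly than the ketene dimerises or than 14 degrades at 110 °C. A second hazard is elimination of the C5 oxygen instead of methanol from 19. The fallback sets out from 14 and returns at 20; it builds ring A stepwise without ever forming an enolate at C4a.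
- Vilsmeier–Haack formylation at C4a ((chloromethylene)dimethyliminium chloride, 2,6-lutidine, CH2Cl2, 0 °C; aqueous NaOAc), the reaction known for C2 of protected glycals, gives the β-methoxy enal F8.
- Aldol addition of the kinetic lithium enolate of 4-phenylbutan-2-one (LiN(iPr)2, THF, −78 °C) gives the β-hydroxy ketone F9.
- Dess–Martin oxidation (NaHCO3, CH2Cl2) gives the β-diketone F10.
- PPTS in toluene at 60 °C closes the pyranone: the enol oxygen adds to C8a and methanol leaves, giving 20.

Step 19. The most likely failure is that the alkyl methoxymethyl ether at O8 resists hydrolysis until conditions are reached under which ring B dehydrates or the C5 aryloxy group is solvolysed or epimerised. The fallback sets out from 27 and returns at 28. ZnBr2 and n-PrSH in CH2Cl2 at 0 °C transfer both methoxymethyl groups to the thiol without Brønsted acid or water and give the acetonide diol F11. The dioxolane alone is then hydrolysed with 80% aqueous AcOH at 40 °C, which gives 28.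

## Further compounds

F1 | step 12 | (3S,4R,5R,6S)-4,5-(isopropylidenedioxy)-6-[(4-methoxybenzyl)oxy]-3-(methoxymethoxy)oct-7-en-2-one | C=C[C@H](OCc1ccc(OC)cc1)[C@H]1OC(C)(C)O[C@H]1[C@H](OCOC)C(C)=O
F2 | step 12 | 2-[(tert-butyldimethylsilyl)oxy] analogue of diene 13 | C=C[C@H](OCc1ccc(OC)cc1)[C@H]1OC(C)(C)O[C@H]1[C@H](OCOC)C(=C)O[Si](C)(C)C(C)(C)C
F3 | step 12 | 1-[(tert-butyldimethylsilyl)oxy] analogue of cyclohexene 14 | CC(C)(C)[Si](C)(C)OC1=C[C@H](OCc2ccc(OC)cc2)[C@H]2OC(C)(C)O[C@H]2[C@@H]1OCOC
F4 | step 18 | 5-epi 4-nitrobenzoate of 21 (5R,6R,7R,8S) | O=c1cc(CCc2ccccc2)oc2c1[C@@H](OC(=O)c1ccc(cc1)[N+](=O)[O-])[C@H]1OC(C)(C)O[C@H]1[C@@H]2OCOC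
F5 | step 18 | 5-epi alcohol (5R,6R,7R,8S)-5-hydroxy-6,7-(isopropylidenedioxy)-8-(methoxymethoxy)-2-(2-phenylethyl)-5,6,7,8-tetrahydro-4H-chromen-4-one | O=c1cc(CCc2ccccc2)oc2c1[C@@H](O)[C@H]1OC(C)(C)O[C@H]1[C@@H]2OCOC
F6 | step 18 | 7-(methoxymethoxy)-2-(2-phenylethyl)-6-(4,4,5,5-tetramethyl-1,3,2-dioxaborolan-2-yl)-4H-chromen-4-one | O=c1cc(CCc2ccccc2)oc2cc(OCOC)c(B3OC(C)(C)C(C)(C)O3)cc12
F7 | step 18 | 6-hydroxy-7-(methoxymethoxy)-2-(2-phenylethyl)-4H-chromen-4-one | O=c1cc(CCc2ccccc2)oc2cc(OCOC)c(O)cc12
F8 | step 14 | 2-methoxy-4,5-(isopropylidenedioxy)-6-[(4-methoxybenzyl)oxy]-3-(methoxymethoxy)cyclohex-1-ene-1-carbaldehyde (configuration as in 14) | COC1=C(C=O)[C@H](OCc2ccc(OC)cc2)[C@H]2OC(C)(C)O[C@H]2[C@@H]1OCOC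
F9 | step 14 | aldol adduct of F8 and 4-phenylbutan-2-one (carbinol mixture) | COC1=C(C(O)CC(=O)CCc2ccccc2)[C@H](OCc2ccc(OC)cc2)[C@H]2OC(C)(C)O[C@H]2[C@@H]1OCOC
F10 | step 14 | 1-(2-methoxycyclohex-1-enyl)-5-phenylpentane-1,3-dione derivative (β-diketone from F9) | COC1=C(C(=O)CC(=O)CCc2ccccc2)[C@H](OCc2ccc(OC)cc2)[C@H]2OC(C)(C)O[C@H]2[C@@H]1OCOC
F11 | step 19 | 6,7-O-isopropylidene derivative of 28 (8-OH and 7′-OH free) | O=c1cc(CCc2ccccc2)oc2c1[C@H](Oc1cc3c(=O)cc(CCc4ccccc4)oc3cc1O)[C@H]1OC(C)(C)O[C@H]1[C@@H]2O
A1 | alternative 1 | 7-(benzyloxy)-4-oxo-2-(2-phenylethyl)-4H-chromen-6-yl 2,3,4-tri-O-benzyl-6-deoxy-α-D-lyxo-hex-5-enopyranoside | C=C1O[C@H](Oc2cc3c(=O)cc(CCc4ccccc4)oc3cc2OCc2ccccc2)[C@@H](OCc2ccccc2)[C@@H](OCc2ccccc2)[C@@H]1OCc1ccccc1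
A2 | alternative 1 | ring B ketone (C8a carbonyl, C4a methylene) with the C5 aryl ether and three benzyl ethers | O=C1C[C@H](Oc2cc3c(=O)cc(CCc4ccccc4)oc3cc2OCc2ccccc2)[C@@H](OCc2ccccc2)[C@@H](OCc2ccccc2)[C@@H]1OCc1ccccc1
A3 | alternative 2 | (4R,5S)-4,5-(isopropylidenedioxy)cyclohex-2-en-1-one | O=C1C=C[C@H]2OC(C)(C)O[C@H]2C1
A4 | alternative 2 | 2-[(tert-butyldimethylsilyl)oxy]-5,6-cis-(isopropylidenedioxy)cyclohexa-1,3-diene | CC(C)(C)[Si](C)(C)OC1=C[C@@H]2OC(C)(C)O[C@@H]2C=C1
A5 | alternative 2 | 2,3-dioxabicyclo[2.2.2]oct-5-ene endoperoxide bridging C5 and C8, with the C8a silyl enol ether and the 6,7-acetonide | CC(C)(C)[Si](C)(C)OC1=C[C@@H]2OO[C@H]1[C@@H]3OC(C)(C)O[C@@H]32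
A6 | alternative 3 | ring B ketone (C8a carbonyl, C4a methylene; O5 tert-butyldimethylsilyl, O6/O7 acetonide, O8 methoxymethyl) | O=C1C[C@H](O[Si](C)(C)C(C)(C)C)[C@H]2OC(C)(C)O[C@H]2[C@@H]1OCOC
A7 | alternative 3 | trimethylsilyl enol ether of A6 (C8a=C4a) | C[Si](C)(C)OC1=C[C@H](O[Si](C)(C)C(C)(C)C)[C@H]2OC(C)(C)O[C@H]2[C@@H]1OCOC
A8 | alternative 3 | (5S,6S,7R,8S)-5-[(tert-butyldimethylsilyl)oxy]-6,7-(isopropylidenedioxy)-8-(methoxymethoxy)-2-(2-phenylethyl)-5,6,7,8-tetrahydro-4H-chromen-4-one | O=c1cc(CCc2ccccc2)oc2c1[C@H](O[Si](C)(C)C(C)(C)C)[C@H]3OC(C)(C)O[C@H]3[C@@H]2OCOC
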